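**Retrosynthetic overview**

1. The target is epigallocatechin 3‑O‑gallate‑(4β→8)‑gallocatechin. The last step is hydrogenolysis of all benzyl‑type ethers; before it, the C4–C8 bond is made by Lewis‑acid union of a C4‑activated, benzylated EGCG electrophile with a protected gallocatechin, the 3‑O‑galloyl group directing 4β. The electrophile comes from natural (−)‑epigallocatechin by benzylation, C4 oxidation and galloylation.
2. The pyran ring of the lower unit (O1–C2–C3–C4–C4a–C8a) is grown from the five‑membered ring of a trans‑2‑aryl‑3‑(hydroxymethyl)‑2,3‑dihydrobenzofuran (O1–C2–C3–C3a–C7a). Ring A shifts from C3 to the exocyclic CH2 through a phenonium ion, so that the CH2 becomes C4 and a sulfonate oxygen returns to C3 with inversion (2,3‑trans).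
3. Enabling feature: ring A of the lower unit is a phloroglucinol ring whose three oxygens (O1 on C8a, O5, O7) stand ortho, ortho and para to the migrating carbon C4a; C4 is an unsubstituted CH2, and the C3 oxygen is trans to the C2 aryl group.
4. The dihydrobenzofuran comes from an enantioselective intramolecular C–H insertion, catalysed by Rh2(PTTL)4, of an aryldiazoacetate built on phloroglucinol tris(3,4,5‑tribenzyloxybenzyl) ether. One ether becomes ring B with C2; the other two stay as protecting groups.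
5. Ring order: dihydrofuran ring (C–H insertion), then lower pyran ring (ring expansion), then union with the upper unit, whose rings are bought with epigallocatechin and gallic acid.

Key step: step 6

Remark: 3,4,5‑tris(benzyloxy)benzyl chloride is treated as a purchasable dendron building block (otherwise one step, SOCl2, from the commercial alcohol); (−)‑epigallocatechin and 3,4,5‑tris(benzyloxy)benzoic acid are commercial.
Remark: the catalyst enantiomer in step 4 is chosen to deliver the 2S dihydrobenzofuran.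
Abbreviations: TBB = 3,4,5‑tris(benzyloxy)benzyl; Bn = benzyl; Ts = 4‑methylbenzenesulfonyl; DTBMP = 2,6‑di‑tert‑butyl‑4‑methylpyridine; EGC = epigallocatechin; EGCG = epigallocatechin 3‑O‑gallate.

**Step 1**
Reactants: 1 benzene‑1,3,5‑triyl triacetate (phloroglucinol triacetate); 2 3,4,5‑tris(benzyloxy)benzyl chloride (three equivalents in all)
Product: 3 1,3,5‑tris(TBB‑oxy)benzene
Conditions: 2 (3.3 equiv), NaH, DMF, 0 °C; H2O (3 equiv) added slowly; 20 °C
Reagents that add atoms: 3,4,5‑tris(benzyloxy)benzyl chloride (compound 2; the second and third equivalents, one TBB group going on each phenol oxygen), ClCc1cc(OCc2ccccc2)c(OCc2ccccc2)c(OCc2ccccc2)c1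
Why: one‑pot deacetylation/threefold Williamson etherification, in which hydroxide made in situ releases each phenoxide slowly and so should favour O‑ over C‑alkylation of phloroglucinol.

**Step 2**
Reactants: 3 1,3,5‑tris(TBB‑oxy)benzene
Product: 5 methyl 2‑oxo‑2‑[2,4,6‑tris(TBB‑oxy)phenyl]acetate, via glyoxyloyl chloride 4 (not isolated)
Conditions: (COCl)2, DTBMP, CH2Cl2, 0 °C; then MeOH, Et3N, 0 °C
Reagents that add atoms: oxalyl chloride, ClC(=O)C(=O)Cl; methanol, CO
Why: uncatalysed Friedel–Crafts acylation of a 1,3,5‑trialkoxybenzene (all three ring positions equivalent, HCl taken up by the hindered pyridine so the benzylic ethers survive), followed by methanolysis of the acid chloride.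

**Step 3**
Reactants: 5 methyl 2‑oxo‑2‑[2,4,6‑tris(TBB‑oxy)phenyl]acetate
Product: 7 methyl 2‑diazo‑2‑[2,4,6‑tris(TBB‑oxy)phenyl]acetate, via tosylhydrazone 6 (not isolated)
Conditions: TsNHNH2, PPTS (cat.), toluene, 70 °C; then DBU, CH2Cl2, 20 °C
Reagents that add atoms: 4‑methylbenzenesulfonohydrazide, Cc1ccc(cc1)S(=O)(=O)NN
Why: condensation at the activated keto group and base‑induced loss of sulfinate (Bamford–Stevens type) is a standard entry to aryldiazoacetates.

**Step 4**
Reactants: 7 methyl 2‑diazo‑2‑[2,4,6‑tris(TBB‑oxy)phenyl]acetate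
Product: 9 methyl (2S,3S)‑trans‑2‑[3,4,5‑tris(benzyloxy)phenyl]‑4,6‑bis(TBB‑oxy)‑2,3‑dihydro‑1‑benzofuran‑3‑carboxylate, via cis ester 8 (not isolated)
Conditions: dirhodium tetrakis(N‑phthaloyl‑tert‑leucinate), Rh2(PTTL)4 (1 mol %, enantiomer giving the 2S ester), toluene, −60 °C; then NaOMe (cat.), MeOH–THF, 20 °C
Reagents that add atoms: none
Why: intramolecular 1,5 C–H insertion of the donor/acceptor dirhodium carbenoid into an ortho benzylic ether C–H (the established enantioselective route to cis‑2‑aryl‑2,3‑dihydrobenzofuran‑3‑carboxylates) should set C2 under control of the chiral carboxylate ligands, the two ortho TBB ethers being identical so that either insertion gives the same product, and NaOMe then epimerises only C3 (α to the ester) to the more stable trans ester.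

**Step 5**
Reactants: 9 trans methyl ester
Product: 10 [(2S,3R)‑trans‑2‑[3,4,5‑tris(benzyloxy)phenyl]‑4,6‑bis(TBB‑oxy)‑2,3‑dihydro‑1‑benzofuran‑3‑yl]methanol
Conditions: LiAlH4, THF, 0 °C
Reagents that add atoms: none
Why: hydride reduction of the ester is faster than enolisation, so the trans relationship and both stereocentres should be kept.

**Step 6**
Reactants: 10 trans dihydrobenzofuran‑3‑ylmethanol
Product: 13 (2R,3S)‑2‑[3,4,5‑tris(benzyloxy)phenyl]‑5,7‑bis(TBB‑oxy)chroman‑3‑yl 4‑methylbenzenesulfonate (2,3‑trans), via primary tosylate 11 (not isolated), via phenonium tosylate ion pair 12 (not isolated)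
Conditions: Ts2O, DTBMP, ClCH2CH2Cl, 0 → 40 °C
Reagents that add atoms: 4‑methylbenzenesulfonic anhydride, Cc1ccc(cc1)S(=O)(=O)OS(=O)(=O)c1ccc(C)cc1
Why: Proposed new method: tosylation of the primary alcohol is followed by ionisation with participation of the ring A ipso carbon (3‑exo‑tet closure of a transient cyclopropane anti to the leaving group), giving a phenonium ion whose cyclopropane is fused to the dihydrofuran ring; with no external nucleophile present the tosylate can only return, either to the CH2 carbon (regenerating 11) or to C3, which cleaves the C3–C4a bond shared by the three‑ and five‑membered rings and thereby turns the dihydrofuran ring into the pyran ring (ring expansion by bond cleavage, no further ring closure). The closest known reaction types are the internal‑return isomerisation of 2‑aryl‑1‑propyl arenesulfonates to 1‑aryl‑2‑propyl arenesulfonates through phenonium ions, the ring‑expanding solvolysis of spirocyclopropyl cyclohexadienones fused to five‑membered rings, and the thermodynamically controlled ring expansion of prolinol esters to 3‑piperidinol esters through aziridinium ions; the step is the microscopic reverse of the ring‑A‑assisted ring contraction that can accompany substitution of activated 2,3‑trans‑flavan‑3‑ols when an external nucleophile captures the ion irreversibly at the primary carbon. The selectivity needed is the site of return, and it is secured by thermodynamics rather than kinetics: every tosylate re‑ionises to the same ion, and 13 should be favoured as a secondary sulfonate in an unstrained six‑membered ring that no longer has the peri repulsion between the 4‑O‑TBB ether and the CH2OTs arm. The three oxygens ortho, ortho and para to C4a make ring A a strong enough neighbouring group to ionise a primary tosylate at 40 °C, and chloride‑free sulfonylation with a non‑nucleophilic pyridine keeps other nucleophiles out. C3 is inverted because tosylate enters anti to the departing C4a, so the trans dihydrobenzofuran should give the 2,3‑trans flavan, while C2 is not touched and keeps the configuration set in step 4.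

**Step 7**
Reactants: 13 trans chroman‑3‑yl tosylate
Product: 14 (2R,3S)‑2‑[3,4,5‑tris(benzyloxy)phenyl]‑5,7‑bis(TBB‑oxy)chroman‑3‑ol (3',4',5'‑tri‑O‑benzyl‑5,7‑bis‑O‑TBB‑gallocatechin)
Conditions: Mg, MeOH–THF, 20 °C
Reagents that add atoms: none
Why: electron‑transfer reduction cleaves the S–O bond of the arenesulfonate, so the C3–O bond and its configuration should be untouched and the benzyl‑type ethers inert.

**Step 8**
Reactants: 15 (−)‑epigallocatechin (EGC)
Product: 16 5,7,3',4',5'‑penta‑O‑benzyl‑EGC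
Conditions: BnBr (5.5 equiv), K2CO3, DMF, argon, 0 → 20 °C
Reagents that add atoms: benzyl bromide (five equivalents, one per phenol), BrCc1ccccc1
Why: Williamson benzylation with a weak base at low temperature should etherify the five phenols only, leaving the secondary 3‑OH free and both stereocentres intact.

**Step 9**
Reactants: 16 penta‑O‑benzyl‑EGC
Product: 17 4β‑(2‑ethoxyethoxy)‑5,7,3',4',5'‑penta‑O‑benzyl‑EGC
Conditions: DDQ, HOCH2CH2OEt, CH2Cl2, 20 °C
Reagents that add atoms: 2‑ethoxyethanol, CCOCCO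
Why: DDQ abstracts hydride from the doubly activated benzylic C4 and the alcohol should trap the cation trans to the 3‑hydroxy group (4β), the standard C4 activation of benzylated flavan‑3‑ols with a free 3‑OH.

**Step 10**
Reactants: 17 4β‑(2‑ethoxyethoxy)‑penta‑O‑benzyl‑EGC; 18 3,4,5‑tris(benzyloxy)benzoic acid
Product: 19 4β‑(2‑ethoxyethoxy)‑octa‑O‑benzyl‑EGCG
Conditions: DCC, DMAP, CH2Cl2, 20 °C
Reagents that add atoms: none
Why: Steglich esterification acylates the secondary 3‑OH under neutral conditions, so the acid‑labile C4 ether and all stereocentres should be kept.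

**Step 11**
Reactants: 19 4β‑(2‑ethoxyethoxy)‑octa‑O‑benzyl‑EGCG; 14 protected gallocatechin (threefold excess)
Product: 20 fully protected EGCG‑(4β→8)‑gallocatechin
Conditions: Me3SiOTf (0.1 equiv), CH2Cl2, −78 °C
Reagents that add atoms: none
Why: Lewis‑acid ionisation of the C4 ether gives a benzylic cation whose α face is covered by the 3‑O‑galloyl carbonyl (dioxolanylium participation), so C8 of 14 (the less hindered nucleophilic ring A position) should attack from the β face to give the 3,4‑trans, 4β→8 Friedel–Crafts product, the excess of 14 suppressing oligomerisation.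

**Step 12**
Reactants: 20 protected dimer
Product: 21 epigallocatechin 3‑O‑gallate‑(4β→8)‑gallocatechin (target)
Conditions: H2 (1 atm), Pd(OH)2/C, THF–MeOH–H2O, 20 °C
Reagents that add atoms: none
Why: hydrogenolysis removes all benzyl and TBB ethers in one operation without touching a stereocentre, the ester or the interflavan bond.

**Compound list**

1 | benzene‑1,3,5‑triyl triacetate | CC(=O)Oc1cc(OC(C)=O)cc(OC(C)=O)c1 | starting material
2 | 3,4,5‑tris(benzyloxy)benzyl chloride | ClCc1cc(OCc2ccccc2)c(OCc2ccccc2)c(OCc2ccccc2)c1 | starting material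
3 | 1,3,5‑tris(TBB‑oxy)benzene | c1(OCc2cc(OCc3ccccc3)c(OCc3ccccc3)c(OCc3ccccc3)c2)cc(OCc2cc(OCc3ccccc3)c(OCc3ccccc3)c(OCc3ccccc3)c2)cc(OCc2cc(OCc3ccccc3)c(OCc3ccccc3)c(OCc3ccccc3)c2)c1 | intermediate
4 | 2‑oxo‑2‑[2,4,6‑tris(TBB‑oxy)phenyl]acetyl chloride | O=C(Cl)C(=O)c1c(OCc2cc(OCc3ccccc3)c(OCc3ccccc3)c(OCc3ccccc3)c2)cc(OCc2cc(OCc3ccccc3)c(OCc3ccccc3)c(OCc3ccccc3)c2)cc1OCc1cc(OCc2ccccc2)c(OCc2ccccc2)c(OCc2ccccc2)c1 | intermediate
5 | methyl 2‑oxo‑2‑[2,4,6‑tris(TBB‑oxy)phenyl]acetate | COC(=O)C(=O)c1c(OCc2cc(OCc3ccccc3)c(OCc3ccccc3)c(OCc3ccccc3)c2)cc(OCc2cc(OCc3ccccc3)c(OCc3ccccc3)c(OCc3ccccc3)c2)cc1OCc1cc(OCc2ccccc2)c(OCc2ccccc2)c(OCc2ccccc2)c1 | intermediate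
6 | N‑tosylhydrazone of 5 | COC(=O)C(=NNS(=O)(=O)c1ccc(C)cc1)c1c(OCc2cc(OCc3ccccc3)c(OCc3ccccc3)c(OCc3ccccc3)c2)cc(OCc2cc(OCc3ccccc3)c(OCc3ccccc3)c(OCc3ccccc3)c2)cc1OCc1cc(OCc2ccccc2)c(OCc2ccccc2)c(OCc2ccccc2)c1 | intermediate
7 | methyl 2‑diazo‑2‑[2,4,6‑tris(TBB‑oxy)phenyl]acetate | COC(=O)C(=[N+]=[N-])c1c(OCc2cc(OCc3ccccc3)c(OCc3ccccc3)c(OCc3ccccc3)c2)cc(OCc2cc(OCc3ccccc3)c(OCc3ccccc3)c(OCc3ccccc3)c2)cc1OCc1cc(OCc2ccccc2)c(OCc2ccccc2)c(OCc2ccccc2)c1 | intermediate
8 | methyl (2S,3R)‑cis‑2‑[3,4,5‑tris(benzyloxy)phenyl]‑4,6‑bis(TBB‑oxy)‑2,3‑dihydro‑1‑benzofuran‑3‑carboxylate | O1c2cc(OCc3cc(OCc4ccccc4)c(OCc4ccccc4)c(OCc4ccccc4)c3)cc(OCc3cc(OCc4ccccc4)c(OCc4ccccc4)c(OCc4ccccc4)c3)c2[C@@H](C(=O)OC)[C@H]1c1cc(OCc2ccccc2)c(OCc2ccccc2)c(OCc2ccccc2)c1 | intermediate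
9 | methyl (2S,3S)‑trans‑2‑[3,4,5‑tris(benzyloxy)phenyl]‑4,6‑bis(TBB‑oxy)‑2,3‑dihydro‑1‑benzofuran‑3‑carboxylate | O1c2cc(OCc3cc(OCc4ccccc4)c(OCc4ccccc4)c(OCc4ccccc4)c3)cc(OCc3cc(OCc4ccccc4)c(OCc4ccccc4)c(OCc4ccccc4)c3)c2[C@H](C(=O)OC)[C@H]1c1cc(OCc2ccccc2)c(OCc2ccccc2)c(OCc2ccccc2)c1 | intermediate
10 | [(2S,3R)‑trans‑2‑[3,4,5‑tris(benzyloxy)phenyl]‑4,6‑bis(TBB‑oxy)‑2,3‑dihydro‑1‑benzofuran‑3‑yl]methanol | O1c2cc(OCc3cc(OCc4ccccc4)c(OCc4ccccc4)c(OCc4ccccc4)c3)cc(OCc3cc(OCc4ccccc4)c(OCc4ccccc4)c(OCc4ccccc4)c3)c2[C@H](CO)[C@H]1c1cc(OCc2ccccc2)c(OCc2ccccc2)c(OCc2ccccc2)c1 | intermediate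
11 | primary 4‑methylbenzenesulfonate of 10 | O1c2cc(OCc3cc(OCc4ccccc4)c(OCc4ccccc4)c(OCc4ccccc4)c3)cc(OCc3cc(OCc4ccccc4)c(OCc4ccccc4)c(OCc4ccccc4)c3)c2[C@H](COS(=O)(=O)c2ccc(C)cc2)[C@H]1c1cc(OCc2ccccc2)c(OCc2ccccc2)c(OCc2ccccc2)c1 | intermediate
12 | ring A phenonium ion (cyclopropane bridging C4a, CH2 and C3, fused to the dihydrofuran ring) with tosylate counter‑ion | [O+]1=C2C=C(OCc3cc(OCc4ccccc4)c(OCc4ccccc4)c(OCc4ccccc4)c3)C=C(OCc3cc(OCc4ccccc4)c(OCc4ccccc4)c(OCc4ccccc4)c3)[C@]23C[C@@H]3[C@H]1c1cc(OCc2ccccc2)c(OCc2ccccc2)c(OCc2ccccc2)c1.Cc1ccc(cc1)S(=O)(=O)[O-] | intermediate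
13 | (2R,3S)‑2‑[3,4,5‑tris(benzyloxy)phenyl]‑5,7‑bis(TBB‑oxy)chroman‑3‑yl 4‑methylbenzenesulfonate | Cc1ccc(cc1)S(=O)(=O)O[C@H]1Cc2c(OCc3cc(OCc4ccccc4)c(OCc4ccccc4)c(OCc4ccccc4)c3)cc(OCc3cc(OCc4ccccc4)c(OCc4ccccc4)c(OCc4ccccc4)c3)cc2O[C@@H]1c1cc(OCc2ccccc2)c(OCc2ccccc2)c(OCc2ccccc2)c1 | intermediate
14 | (2R,3S)‑2‑[3,4,5‑tris(benzyloxy)phenyl]‑5,7‑bis(TBB‑oxy)chroman‑3‑ol | O[C@H]1Cc2c(OCc3cc(OCc4ccccc4)c(OCc4ccccc4)c(OCc4ccccc4)c3)cc(OCc3cc(OCc4ccccc4)c(OCc4ccccc4)c(OCc4ccccc4)c3)cc2O[C@@H]1c1cc(OCc2ccccc2)c(OCc2ccccc2)c(OCc2ccccc2)c1 | intermediate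
15 | (−)‑epigallocatechin | O[C@@H]1Cc2c(O)cc(O)cc2O[C@@H]1c1cc(O)c(O)c(O)c1 | starting material
16 | 5,7,3',4',5'‑penta‑O‑benzyl‑EGC | O[C@@H]1Cc2c(OCc3ccccc3)cc(OCc3ccccc3)cc2O[C@@H]1c1cc(OCc2ccccc2)c(OCc2ccccc2)c(OCc2ccccc2)c1 | intermediate
17 | 4β‑(2‑ethoxyethoxy)‑5,7,3',4',5'‑penta‑O‑benzyl‑EGC | O[C@@H]1[C@@H](OCCOCC)c2c(OCc3ccccc3)cc(OCc3ccccc3)cc2O[C@@H]1c1cc(OCc2ccccc2)c(OCc2ccccc2)c(OCc2ccccc2)c1 | intermediate
18 | 3,4,5‑tris(benzyloxy)benzoic acid | OC(=O)c1cc(OCc2ccccc2)c(OCc2ccccc2)c(OCc2ccccc2)c1 | starting material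
19 | 4β‑(2‑ethoxyethoxy)‑octa‑O‑benzyl‑EGCG | O=C(O[C@@H]1[C@@H](OCCOCC)c2c(OCc3ccccc3)cc(OCc3ccccc3)cc2O[C@@H]1c1cc(OCc2ccccc2)c(OCc2ccccc2)c(OCc2ccccc2)c1)c1cc(OCc2ccccc2)c(OCc2ccccc2)c(OCc2ccccc2)c1 | intermediate
20 | fully protected EGCG‑(4β→8)‑gallocatechin (upper unit octa‑O‑benzyl; lower unit 3',4',5'‑tri‑O‑benzyl‑5,7‑bis‑O‑TBB, 3‑OH free) | O=C(O[C@@H]1[C@@H](c2c(OCc4cc(OCc5ccccc5)c(OCc5ccccc5)c(OCc5ccccc5)c4)cc(OCc4cc(OCc5ccccc5)c(OCc5ccccc5)c(OCc5ccccc5)c4)c3c2O[C@H](c2cc(OCc4ccccc4)c(OCc4ccccc4)c(OCc4ccccc4)c2)[C@@H](O)C3)c2c(OCc3ccccc3)cc(OCc3ccccc3)cc2O[C@@H]1c1cc(OCc2ccccc2)c(OCc2ccccc2)c(OCc2ccccc2)c1)c1cc(OCc2ccccc2)c(OCc2ccccc2)c(OCc2ccccc2)c1 | intermediate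
21 | epigallocatechin 3‑O‑gallate‑(4β→8)‑gallocatechin | O=C(O[C@@H]1[C@@H](c2c(O)cc(O)c3c2O[C@H](c2cc(O)c(O)c(O)c2)[C@@H](O)C3)c2c(O)cc(O)cc2O[C@@H]1c1cc(O)c(O)c(O)c1)c1cc(O)c(O)c(O)c1 | target

**Step count and risks**

Total steps: 12. Longest linear sequence: 9 (steps 1 to 7, then 11 and 12).

Steps most likely to fail:

Step 6 (Proposed new method). Return of tosylate to the primary carbon may dominate kinetically, so that equilibrium is approached slowly. This leaves time for proton loss from the phenonium ion (flavene formation), a 1,2‑hydride shift with aromatisation to a 3‑methylbenzofuran, migration of ring B from C2 to C3 in the secondary tosylate, or acid‑induced opening of the benzylic C2–O1 ether. The fallback uses known chemistry, the kinetically controlled solvolytic 1,2‑aryl shift of β‑aryl primary sulfonates to rearranged secondary alcohols. It sets out from 10, which is converted with Ms2O and DTBMP in CH2Cl2 at 0 °C into the primary methanesulfonate F1; this is solvolysed in NaHCO3‑buffered aqueous acetone at 40 °C. Water captures the same ion irreversibly: capture at C3 gives 14 directly, capture at the CH2 carbon gives back 10, which is separated and resubmitted. The fallback comes back to the route at 14 and bypasses 13 and step 7.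

Step 4. The catalyst may discriminate poorly between the enantiotopic benzylic hydrogens because the carbenoid is flanked by two ortho ethers, and carbenoid dimerisation may compete.

Step 11. The C4 cation may attack C6 instead of C8 or attack the coupled product (oligomers), the β selectivity may erode, and the acid may cleave TBB ethers. The fallback changes the electrophile and its mode of activation. It sets out from 19, which with phenylmethanethiol and BF3·OEt2 in CH2Cl2 at −78 °C should give the 4β‑benzylthio ether F2. This thioether is activated with the thiophilic salt AgBF4 in the presence of 14 and DTBMP (THF–CH2Cl2, −78 → 0 °C) under buffered conditions; the product carries no leaving group and so cannot be re‑activated. The fallback comes back at 20.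

**Further compounds**

F1 | step 6 | [(2S,3R)‑trans‑2‑[3,4,5‑tris(benzyloxy)phenyl]‑4,6‑bis(TBB‑oxy)‑2,3‑dihydro‑1‑benzofuran‑3‑yl]methyl methanesulfonate | O1c2cc(OCc3cc(OCc4ccccc4)c(OCc4ccccc4)c(OCc4ccccc4)c3)cc(OCc3cc(OCc4ccccc4)c(OCc4ccccc4)c(OCc4ccccc4)c3)c2[C@H](COS(C)(=O)=O)[C@H]1c1cc(OCc2ccccc2)c(OCc2ccccc2)c(OCc2ccccc2)c1
F2 | step 11 | 4β‑(benzylthio)‑octa‑O‑benzyl‑EGCG | O=C(O[C@@H]1[C@@H](SCc2ccccc2)c2c(OCc3ccccc3)cc(OCc3ccccc3)cc2O[C@@H]1c1cc(OCc2ccccc2)c(OCc2ccccc2)c(OCc2ccccc2)c1)c1cc(OCc2ccccc2)c(OCc2ccccc2)c(OCc2ccccc2)c1
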